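**Retrosynthetic overview**

1. Building blocks: (S)-citronellol 1 supplies C13 and is advanced through chloride 2 and allylic alcohol 3 to allylic bromide 4; nerol 5 supplies the Z-olefin and is advanced through chloride 6 to barium reagent 7.
2. C–C disconnection: the allyl–allyl bond between 4 and 7 gives the (6E,10Z)-chlorotriene 8.
3. C–O disconnection: the C15–O acetate bond, made by displacing the primary chloride of 8, gives acyclic trienyl acetate 9.
4. Key C–O disconnection: the tertiary C8–O bond of target 10 is made last, by catalyst-directed capture of water at C8. The same event closes ring A first (C4–C5) and ring B second (C9–C10).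
5. Stereochemical logic: the Z-olefin gives the cis ring fusion, the E-olefin with a chair ring B gives C9 and C8, and the chiral acid sets the absolute sense; C13 comes from 1.

Assumption: the SMILES is taken literally as (5S,8R,9R,10R,13S), with H-5 and CH3-20 cis (a cis-fused 10-epi-labdane), so trans-fused sclareol (10S) cannot serve as a chiral-pool source.

Numbering: acyclic compounds are numbered from the CH2X end; the bicycle uses labdane numbering (chain C7, C6, C11, C10, C15, C3 become labdane C8, C9, C10, C5, C4, C13).

Acid A (step 7): HN[P(=NSO2CF3)(O2C20H10Ar2)]2, a C2-symmetric imidodiphosphorimidate in which each O2C20H10Ar2 is a 3,3′-diaryl-1,1′-binaphthalene-2,2′-diolate and Ar = 3,5-bis(trifluoromethyl)phenyl. It is used as the enantiomer that delivers the decalin of 10, with the sense checked in the first analytical run; Ar is the tuning handle.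

**Step 1**
Reactants: 1 (S)-citronellol [(3S)-3,7-dimethyloct-6-en-1-ol]
Product: 2 (S)-citronellyl chloride [(6S)-8-chloro-2,6-dimethyloct-2-ene]
Conditions: PPh3, CCl4, 70 °C
Reagents that add atoms: carbon tetrachloride, ClC(Cl)(Cl)Cl
Why: Appel chlorination replaces the primary hydroxyl by SN2 displacement of an oxyphosphonium group without touching the olefin or the stereocentre, and the chloride is an organometallic-stable placeholder for the acetate.

**Step 2**
Reactants: 2 (S)-citronellyl chloride
Product: 3 (2E,6S)-8-chloro-2,6-dimethyloct-2-en-1-ol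
Conditions: SeO2 (10 mol %), tBuOOH (2.5 equiv), salicylic acid (10 mol %), CH2Cl2, 23 °C
Reagents that add atoms: tert-butyl hydroperoxide, CC(C)(C)OO (net oxygen source, relayed through selenium dioxide, O=[Se]=O)
Why: Catalytic selenium dioxide allylic oxidation (ene reaction then [2,3]-sigmatropic shift) hydroxylates only the E-methyl group of the terminal trisubstituted olefin, so the E-allylic alcohol results.

**Step 3**
Reactants: 3 (2E,6S)-8-chloro-2,6-dimethyloct-2-en-1-ol
Product: 4 (2E,6S)-1-bromo-8-chloro-2,6-dimethyloct-2-ene
Conditions: CBr4, PPh3, CH2Cl2, 0 °C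
Reagents that add atoms: carbon tetrabromide, BrC(Br)(Br)Br
Why: Appel bromination of the primary allylic alcohol is a direct SN2 displacement at 0 °C, so the E-olefin is kept and the unactivated primary chloride is untouched.

**Step 4**
Reactants: 5 nerol [(2Z)-3,7-dimethylocta-2,6-dien-1-ol]
Product: 6 neryl chloride [(2Z)-1-chloro-3,7-dimethylocta-2,6-diene]
Conditions: N-chlorosuccinimide, Me2S, CH2Cl2, −30 to 0 °C
Reagents that add atoms: N-chlorosuccinimide, O=C1CCC(=O)N1Cl
Why: Corey–Kim chlorination (alkoxysulfonium formation, then SN2 by chloride) gives the primary allylic chloride at low temperature without allylic transposition or Z-to-E isomerisation.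

**Step 5**
Reactants: 6 neryl chloride; 4 (2E,6S)-1-bromo-8-chloro-2,6-dimethyloct-2-ene
Product: 8 (3S,6E,10Z)-1-chloro-3,7,11,15-tetramethylhexadeca-6,10,14-triene, via nerylbarium chloride 7 (not isolated)
Conditions: BaI2, lithium biphenylide (from Li and biphenyl), THF, 23 °C; then 6 (1.5 equiv), −78 °C; then 4, −78 °C
Reagents that add atoms: none
Why: In this allylic-barium allyl–allyl cross-coupling the barium reagent formed at −78 °C is configurationally stable and joins its α-carbon to the α-carbon of the allylic bromide, so the Z-olefin of 7 and the E-olefin of 4 are both retained, while the primary alkyl chloride is inert at this temperature.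

**Step 6**
Reactants: 8 (3S,6E,10Z)-1-chloro-3,7,11,15-tetramethylhexadeca-6,10,14-triene
Product: 9 (3S,6E,10Z)-3,7,11,15-tetramethylhexadeca-6,10,14-trien-1-yl acetate
Conditions: CsOAc (3 equiv), NaI (10 mol %), DMF, 80 °C
Reagents that add atoms: caesium acetate, CC(=O)[O-].[Cs+]
Why: Iodide-assisted SN2 displacement of the unhindered primary chloride by acetate forms the C15–O bond under neutral conditions that leave the three olefins and C13 alone.

**Step 7**
Reactants: 9 (3S,6E,10Z)-3,7,11,15-tetramethylhexadeca-6,10,14-trien-1-yl acetate
Product: 10 (5S,8R,9R,10R,13S)-8-hydroxylabdan-15-yl acetate, 5,10-cis-fused {[(3S)-5-[(1R,2R,4aS,8aR)-2-hydroxy-2,5,5,8a-tetramethyldecahydronaphthalen-1-yl]-3-methylpentyl] acetate}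
Conditions: acid A (5 mol %), H2O (3 equiv), (CF3)3COH/CH2Cl2 (3:1), −20 °C
Reagents that add atoms: water, O
Why: Proposed new method: the confined chiral acid, in a non-nucleophilic cation-stabilising fluoroalcohol, protonates one face of the terminal olefin of folded 9 inside its anion pocket; the charge is passed by anti addition across the Z-olefin (H-5 and CH3-20 cis, C5 and C10) and then across the E-olefin through a chair ring B (side chain equatorial and trans to CH3-20, C9) to C8, where a water molecule hydrogen-bonded to the sulfonyl imide of the counter-anion adds anti to the new C9–C10 bond (equatorial C8–O, 8R) and returns the proton to the catalyst, so the absolute sense is catalyst-controlled and the remote C13 centre is not needed; the closest known reaction types are the confined-Brønsted-acid-catalysed enantioselective cyclisation of E,E-homofarnesol-type polyenes ended by an internal hydroxyl and acid-catalysed asymmetric hydroalkoxylation of unactivated olefins, and new here are intermolecular water as the terminating nucleophile and a Z-configured internal olefin.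

**Compound list**

1 | (S)-citronellol, (3S)-3,7-dimethyloct-6-en-1-ol | OCC[C@@H](C)CCC=C(C)C | starting material
2 | (S)-citronellyl chloride, (6S)-8-chloro-2,6-dimethyloct-2-ene | ClCC[C@@H](C)CCC=C(C)C | intermediate
3 | (2E,6S)-8-chloro-2,6-dimethyloct-2-en-1-ol | ClCC[C@@H](C)CC/C=C(\C)CO | intermediate
4 | (2E,6S)-1-bromo-8-chloro-2,6-dimethyloct-2-ene | ClCC[C@@H](C)CC/C=C(\C)CBr | intermediate
5 | nerol, (2Z)-3,7-dimethylocta-2,6-dien-1-ol | CC(C)=CCC/C(C)=C\CO | starting material
6 | neryl chloride, (2Z)-1-chloro-3,7-dimethylocta-2,6-diene | CC(C)=CCC/C(C)=C\CCl | intermediate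
7 | nerylbarium chloride, [(2Z)-3,7-dimethylocta-2,6-dien-1-yl]barium chloride | CC(C)=CCC/C(C)=C\C[Ba]Cl | intermediate (not isolated)
8 | (3S,6E,10Z)-1-chloro-3,7,11,15-tetramethylhexadeca-6,10,14-triene | ClCC[C@@H](C)CC/C=C(\C)CC/C=C(/C)CCC=C(C)C | intermediate
9 | (3S,6E,10Z)-3,7,11,15-tetramethylhexadeca-6,10,14-trien-1-yl acetate | CC(=O)OCC[C@@H](C)CC/C=C(\C)CC/C=C(/C)CCC=C(C)C | intermediate
10 | (5S,8R,9R,10R,13S)-8-hydroxylabdan-15-yl acetate, 5,10-cis-fused | CC(=O)OCC[C@@H](C)CC[C@@H]1[C@]2(C)CCCC(C)(C)[C@@H]2CC[C@@]1(C)O | target

**Step count and risks**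

Total steps: 7. Longest linear sequence: 6 steps (1 → 2 → 3 → 4 → 8 → 9 → 10); the nerol branch adds one step before the coupling.

Steps most likely to fail:

Step 7 (the proposed new hydrative bicyclisation). Water may level the acid, C8 may lose a proton instead of taking up water, the Z-olefin may react stepwise and leak to trans-fused material, or the facial control may be low. The fallback uses known chemistry, sets out from 9 and comes back at 10. Compound 9 is cyclised with the achiral superacid FSO3H in 2-nitropropane at −78 °C, a known cyclisation of polyprenyl acetates in which a Z internal olefin gives the cis ring fusion. This gives the ring-B olefin with the decalin configured as in 10, (13S)-5,10-cis-labd-7-en-15-yl acetate F1, as a roughly 1:1 mixture with the ring-antipodal olefin on the same 13S chain F2. Mukaiyama hydration of the mixture (Co(acac)2, PhSiH3, O2, THF, 23 °C) then forms the C8–O bond by hydrogen-atom transfer to C7 and oxygen capture at the tertiary C8 radical. Compound 10 is separated by preparative HPLC from the ring-antipodal hydroxy acetate F3 and from any C8 epimers. This costs one more step and at best half of the material.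

Step 5 (allylic barium coupling). Risks are homocoupling of 6, some γ-attack, and attack of residual reductant on the C–Cl bond. The fallback sets out from 6 and 4 and comes back at 8. Compound 6 is treated with PhSO2Na in DMF at 23 °C to give neryl phenyl sulfone F4. Its lithium carbanion (nBuLi, THF, −78 °C) is alkylated by 4 at the allylic bromide to give (3S,6E,10Z)-1-chloro-3,7,11,15-tetramethyl-9-(phenylsulfonyl)hexadeca-6,10,14-triene F5 as a mixture of C9 epimers. PdCl2(dppp)-catalysed reduction with LiEt3BH (THF, 0 °C, short contact to spare the primary chloride) removes the sulfonyl group with retention of olefin positions and geometries and returns 8.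

Step 2 (allylic oxidation). Conversion is typically moderate and some over-oxidation to the enal occurs. The fallback sets out from 2 and comes back at 3. Ozonolysis of 2 (O3, CH2Cl2/MeOH, −78 °C; then Me2S) gives (4S)-6-chloro-4-methylhexanal F6. Wittig olefination with the stabilised ylide Ph3P=C(CH3)CO2Et (toluene, 80 °C) gives the E-enoate ethyl (2E,6S)-8-chloro-2,6-dimethyloct-2-enoate F7. Reduction with iBu2AlH (CH2Cl2, −78 °C) gives 3.

**Further compounds**

F1 | step 7 | (13S)-5,10-cis-labd-7-en-15-yl acetate, C5, C9, C10 configured as in 10 | CC(=O)OCC[C@@H](C)CC[C@@H]1[C@]2(C)CCCC(C)(C)[C@@H]2CC=C1C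
F2 | step 7 | ring-antipodal olefin, diastereomer of F1 with the mirror-image decalin and 13S | CC(=O)OCC[C@@H](C)CC[C@H]1[C@@]2(C)CCCC(C)(C)[C@H]2CC=C1C
F3 | step 7 | ring-antipodal hydroxy acetate, (5R,8S,9S,10S,13S)-8-hydroxylabdan-15-yl acetate | CC(=O)OCC[C@@H](C)CC[C@H]1[C@@]2(C)CCCC(C)(C)[C@H]2CC[C@]1(C)O
F4 | step 5 | neryl phenyl sulfone, [(2Z)-3,7-dimethylocta-2,6-dien-1-yl]sulfonylbenzene | CC(C)=CCC/C(C)=C\CS(=O)(=O)c1ccccc1
F5 | step 5 | (3S,6E,10Z)-1-chloro-3,7,11,15-tetramethyl-9-(phenylsulfonyl)hexadeca-6,10,14-triene, C9 epimers | ClCC[C@@H](C)CC/C=C(\C)CC(/C=C(/C)CCC=C(C)C)S(=O)(=O)c1ccccc1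
F6 | step 2 | (4S)-6-chloro-4-methylhexanal | ClCC[C@@H](C)CCC=O
F7 | step 2 | ethyl (2E,6S)-8-chloro-2,6-dimethyloct-2-enoate | ClCC[C@@H](C)CC/C=C(\C)C(=O)OCC
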